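## The problem

The target (19) is a C22 oxylipin made of three units joined by single bonds. These are a (Z)-oct-4-enolide (ring O and C1–C7), a trans-1,2-disubstituted cyclopropane (C8–C10, attached through C7–C8 and C10–C11), and a side chain C11–C22 with carbinols at C11 and C14, an E alkene C12=C13 between them and a skipped Z alkene C16=C17. No rings are fused, so the work is to assemble a chain and to close a three-membered and an eight-membered ring on it. Five stereocentres must be set in one absolute sense: C7 (R), C8 (R), C10 (R), C11 (R) and C14 (S). C8 and C10 can be set together from an E alkene. A trans-cyclopropane passes little facial bias to an attached carbonyl group, so C7 and C11 each need reagent control, and C14 is insulated by the C12=C13 alkene and must arrive with its own fragment. The molecule is fragile: the strained lactone opens with nucleophiles and bases, C11 is both allylic and cyclopropylcarbinylic and ionises with acid, and the Z alkenes must keep their geometry. The opening for a short synthesis is that two of the three alkenes can be made from vinyl groups: C4=C5 inside the lactone ring and C12=C13 between the two carbinols. C16=C17 is an ordinary internal alkene that reacts much more slowly with metathesis catalysts, so both the lactone closure and the union with C13–C22 can be left to one metathesis operation at the end, with all hydroxyl groups free.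

## Retrosynthesis

**19 ⇒ 10 + 17 (cut C4=C5 and C12=C13).** The neighbouring cuts are the acyl bond O–C1 and the bond C11–C12. The first means lactonisation to a medium ring and needs both carbinols protected. The second means adding an alkenyl metal to an aldehyde that already carries the strained lactone, with weak control at C11. Cutting the two alkenes instead turns ring closure and fragment union into the pairing of vinyl termini, and no carbinol needs protection. The precursors are the acyclic triene ester 10 (15 carbons, four stereocentres, no medium ring) and the dienol 17 (11 carbons, one stereocentre). The forward reaction must close the ring between the pentenoate and allyl termini before or faster than any intermolecular event, join the C11 vinyl carbinol to 17 with E geometry, and leave the Z alkenes untouched.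

**10 ⇒ 9 (cut C11–C12).** The vinyl group is removed from the C11 carbinol, leaving the cyclopropanecarbaldehyde 9. The alternative cut C10–C11 would need a configurationally defined cyclopropyl metal and acrolein. The chosen cut needs only an aldehyde that comes straight from a primary alcohol. The precursor has one stereocentre and two carbons fewer. The forward step must deliver a vinyl group to one aldehyde face under reagent control with a nucleophile that ignores the pentenoate ester, which points to an organozinc reagent with a chiral amino alcohol.

**9 ⇒ 8 ⇒ 7 ⇒ 5 + 6 (adjust C11, cut O–C1 of the ester).** The aldehyde is traced to the primary alcohol 8 and its silyl ether 7, and the ester bond is cut to give alcohol 5 and pent-4-enoic acid 6. Forming this bond now is a simple intermolecular acylation, whereas later it would be a difficult ring closure. The pentenoate also protects the C7 hydroxyl during the work at C11. Desilylation and oxidation must spare the ester; acyl migration to the new primary hydroxyl is ruled out by the trans-cyclopropane between them.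

**5 ⇒ 4 (cut C6–C7).** Removing the allyl group leaves aldehyde 4. One bond construction supplies the C7 stereocentre and the C4–C6 terminus for the later ring closure. The alternative cut C7–C8 would again need a chiral cyclopropyl nucleophile. The forward reaction is an allylboration with a chiral allylborane, which must override the small bias of the ring.

**4 ⇒ 3 ⇒ 2 ⇒ 1 (cut C8–C9 and C9–C10).** The aldehyde comes from alcohol 3, and the ring from methylene transfer to the E-allylic alcohol 2. Alcohol 2 is the mono-silyl ether of the symmetrical diol 1, whose two ends are equivalent, so no regioisomer can arise. The free hydroxyl of 2 is the handle for a ligand-controlled zinc carbenoid, which must set C8 and C10 in one enantioselective, stereospecific step.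

**17 ⇒ 15 ⇒ 14 ⇒ 11 + 12 (cut the terminal vinyl carbon, adjust C16=C17, cut C15–C16).** The vinyl carbinol of 17 is traced to chlorohydrin 15 by one-carbon homologation of its epoxide 16 with a sulfonium ylide. The Z alkene comes from the alkyne 14, and 14 from acetylide 13 (from hept-1-yne 11) opening (S)-epichlorohydrin 12. C14 thus comes from the chiral pool and no protecting group is needed. The alkyne is reduced before the vinyl group exists, so no terminal alkene competes.

## Roads not taken

**Alternative 1:** The cyclopropane is cut at both bonds to C9 and traced to the chiral pool. The forward key step is a Simmons–Smith methylene transfer (Et2Zn, CH2I2) to the C2-symmetric E-alkene bis-acetonide A2, made from D-mannitol A3. The dioxolane oxygens on both sides steer the zinc carbenoid to the same face and give the trans-cyclopropane bis-acetonide A1, which holds C6–C12 with C7 and C11 already oxygenated.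
- Merits: C7 and C11 come from the sugar, C8 and C10 follow by substrate direction, and no chiral reagent is consumed. On stereochemical certainty this road is better than the chosen one, which needs three reagent-controlled steps for the same four centres.
- Weak points: the two ends of A1 are identical while the two ends of C6–C12 in 19 are not, so one acetonide must be removed statistically. C6 must lose its oxygen and gain the C1–C5 chain, C12 must become an alkene carbon, and the C7 and C11 hydroxyls need different protecting groups throughout. Lactone and side chain are then still made by separate lactonisation and olefination steps.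
- Comparison: the chosen plan sets against the surer stereocontrol a much shorter sequence, in which C6 and C12 are introduced directly as the vinyl carbons the final metathesis needs and no secondary carbinol is ever protected.

**Alternative 2:** The cut is on both sides of C11, at C10–C11 and C11–C12. In the forward sense dichloromethyllithium A7 inserts into the C–B bond of the cyclopropylboronic ester A5 (1,2-migration of C10 from boron to carbon, promoted by ZnCl2). The E-alkenylmagnesium bromide A6 then displaces the remaining chloride by a second 1,2-migration, giving the full skeleton A4 with boron at C11 in one flask. Oxidation of the C–B bond and desilylation would follow.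
- Merits: three components are joined convergently, the C11 configuration is dictated by the inexpensive diol on boron, and the E geometry of C12=C13 is brought in intact. On these points this road is at least as good as the chosen one, since it avoids the geometric and statistical questions of a cross-metathesis.
- Weak points: A5 already contains the strained lactone, and both A7 and A6 are hard nucleophiles that can add to it. The carbon bearing chloride after the first migration is cyclopropylcarbinylic, so the zinc Lewis acid can open the ring to a homoallyl system. A4 is an allylic boronic ester, prone to 1,3-boron shift before oxidation. A6 needs a multistep synthesis with E geometry next to a Z alkene and a silyl ether, and A4 is still two steps from 19.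
- Comparison: the chosen plan sets against the one-flask control at C11 the fact that no organometallic reagent ever meets the lactone, which forms only in the last step, and that its chain fragment 17 takes three steps without a protecting group.

**Alternative 3:** The cyclopropane is cut at C8–C10 and C9–C10, and the lactone is made first. The forward key step is carbene transfer from tert-butyl diazoacetate A10 to the terminal vinyl group of the 8-vinyl lactone A9 with RuCl2(iPr-pybox)(C2H4), giving the trans-cyclopropane ester A8 (C1–C11). A9 would be drawn from cleavage of (1Z,5Z)-cycloocta-1,5-diene A11, whose ring already holds the Z alkene and the spacing of C1–C8.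
- Merits: the starting material is very cheap, the Z geometry of C4=C5 is never in question, chirality for C8 and C10 comes from a catalyst, and the catalyst prefers terminal over 1,2-disubstituted alkenes. In catalyst economy this road is better than the chosen one.
- Weak points: the vinyl group of A9 is α-branched and allylic to an acyloxy group, a class that takes up carbenes less readily than styrenes, so diazo dimerisation competes. The catalyst must impose trans geometry and absolute sense against the existing C7 centre (matched or mismatched). The cleavage of A11 must also deliver C7 enantiopure. A8 ends at C11 as an ester that must be taken down to the aldehyde in the presence of the lactone. Above all, the C11 configuration, C12=C13 and C13–C22 remain unsolved and would need nucleophiles that endanger the lactone.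
- Comparison: the chosen plan uses stoichiometric chiral reagents where this road uses a catalyst, and sets against that a key step that finishes the molecule.

Key step: step 12

Remark: the cross-metathesis partner carries eleven carbons (C13–C22 plus the methylene that leaves as ethene) and is therefore (S,Z)-undeca-1,5-dien-3-ol (17).
Remark: the sense of induction in steps 2, 4 and 8 is assigned by analogy with the standard model substrates (cinnamyl alcohol for the cyclopropanation, benzaldehyde for the allylboration and the organozinc addition). Should a step show the opposite sense, the enantiomeric ligand or reagent is used.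
Remark: (E)-but-2-ene-1,4-diol is taken as purchasable; otherwise it is one step from but-2-yne-1,4-diol by LiAlH4 reduction.

## Route

Step 1
Reactants: 1 (E)-but-2-ene-1,4-diol
Product: 2 (E)-4-((tert-butyldiphenylsilyl)oxy)but-2-en-1-ol
Conditions: NaH (1.0 equiv), THF, 0 °C to rt; TBDPSCl (1.0 equiv), rt
Reagents that add atoms: tert-butyl(chloro)diphenylsilane, CC(C)(C)[Si](Cl)(c1ccccc1)c1ccccc1
Why: O-silylation of the mono-sodium alkoxide of a symmetrical diol, which reacts with one equivalent of silyl chloride mainly once; the two hydroxyls of 1 are equivalent, so no regioisomer can form.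

Step 2
Reactants: 2 (E)-4-((tert-butyldiphenylsilyl)oxy)but-2-en-1-ol
Product: 3 ((1R,2R)-2-(((tert-butyldiphenylsilyl)oxy)methyl)cyclopropyl)methanol
Conditions: Et2Zn, CH2I2, DME, CH2Cl2, −10 °C [Zn(CH2I)2·DME]; (4S,5S)-2-butyl-N,N,N',N'-tetramethyl-1,3,2-dioxaborolane-4,5-dicarboxamide (1.2 equiv), −10 °C to rt; aq. NH4Cl
Reagents that add atoms: diiodomethane, ICI
Why: Charette asymmetric Simmons–Smith cyclopropanation: the zinc alkoxide of 2 binds the chiral dioxaborolane, which delivers the zinc carbenoid to one alkene face, and the stereospecific methylene transfer turns the E alkene into the trans ring, so C8 and C10 are set together by the ligand. The (4S,5S) ligand is chosen because its enantiomer gives the (1S,2S) series from E-allylic alcohols.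

Step 3
Reactants: 3 ((1R,2R)-2-(((tert-butyldiphenylsilyl)oxy)methyl)cyclopropyl)methanol
Product: 4 (1R,2R)-2-(((tert-butyldiphenylsilyl)oxy)methyl)cyclopropane-1-carbaldehyde
Conditions: TEMPO (10 mol%), PhI(OAc)2 (1.1 equiv), CH2Cl2, rt
Reagents that add atoms: none
Why: TEMPO-catalysed oxidation (oxoammonium mechanism) stops at the aldehyde under near-neutral conditions; the trans-cyclopropane α-centre is not epimerised and the silyl ether is inert.

Step 4
Reactants: 4 (1R,2R)-2-(((tert-butyldiphenylsilyl)oxy)methyl)cyclopropane-1-carbaldehyde
Product: 5 (R)-1-((1R,2R)-2-(((tert-butyldiphenylsilyl)oxy)methyl)cyclopropyl)but-3-en-1-ol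
Conditions: (+)-Ipc2BOMe, CH2=CHCH2MgBr, Et2O, −78 °C to rt; 4, −78 °C; then NaOH, H2O2, 0 °C to rt
Reagents that add atoms: allylmagnesium bromide, C=CC[Mg]Br (its allyl group is delivered through (+)-B-allyldiisopinocampheylborane, C=CCB([C@H]1C[C@H]2C[C@@H]([C@@H]1C)C2(C)C)[C@H]1C[C@H]2C[C@@H]([C@@H]1C)C2(C)C)
Why: Brown allylboration through a closed chair-like six-membered transition state; the isopinocampheyl groups of the reagent from (−)-α-pinene send the allyl group to the Re face of the aldehyde and set C7 as R under reagent control (the enantiomeric reagent attacks the Si face). The ring centres lie outside the forming six-membered array and should not override the reagent.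

Step 5
Reactants: 5 (R)-1-((1R,2R)-2-(((tert-butyldiphenylsilyl)oxy)methyl)cyclopropyl)but-3-en-1-ol; 6 pent-4-enoic acid
Product: 7 (R)-1-((1R,2R)-2-(((tert-butyldiphenylsilyl)oxy)methyl)cyclopropyl)but-3-en-1-yl pent-4-enoate
Conditions: DCC, DMAP (cat.), CH2Cl2, 0 °C to rt
Reagents that add atoms: none
Why: Steglich esterification (carbodiimide activation, acyl transfer by DMAP) acylates the secondary hydroxyl without breaking the C7–O bond, so C7 keeps its configuration; the medium is non-acidic, so the cyclopropyl carbinol does not ionise.

Step 6
Reactants: 7 (R)-1-((1R,2R)-2-(((tert-butyldiphenylsilyl)oxy)methyl)cyclopropyl)but-3-en-1-yl pent-4-enoate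
Product: 8 (R)-1-((1R,2R)-2-(hydroxymethyl)cyclopropyl)but-3-en-1-yl pent-4-enoate
Conditions: TBAF, AcOH, THF, 0 °C to rt
Reagents that add atoms: none
Why: Fluoride-mediated desilylation driven by Si–F bond formation; buffering with AcOH keeps the ester intact, and acyl migration to the new primary hydroxyl cannot occur across the trans-cyclopropane.

Step 7
Reactants: 8 (R)-1-((1R,2R)-2-(hydroxymethyl)cyclopropyl)but-3-en-1-yl pent-4-enoate
Product: 9 (R)-1-((1R,2R)-2-formylcyclopropyl)but-3-en-1-yl pent-4-enoate
Conditions: TEMPO (10 mol%), PhI(OAc)2 (1.1 equiv), CH2Cl2, rt
Reagents that add atoms: none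
Why: Same TEMPO-catalysed oxidation as in step 3; terminal alkenes and the ester are inert to the oxoammonium salt, and the aldehyde is used without delay.

Step 8
Reactants: 9 (R)-1-((1R,2R)-2-formylcyclopropyl)but-3-en-1-yl pent-4-enoate
Product: 10 (R)-1-((1R,2R)-2-((R)-1-hydroxyallyl)cyclopropyl)but-3-en-1-yl pent-4-enoate
Conditions: Zn(CH=CH2)2 (2 equiv, prepared beforehand from vinylmagnesium bromide and ZnCl2), (+)-MIB [(2R)-3-exo-morpholinoisoborneol, 15 mol%], toluene–Et2O, −30 to 0 °C; aq. NH4Cl
Reagents that add atoms: divinylzinc, C=C[Zn]C=C
Why: Amino-alcohol-catalysed addition of a diorganozinc to an aldehyde (ligand-accelerated catalysis through a zinc aminoalkoxide that binds aldehyde and reagent); organozincs do not attack the ester. (+)-MIB directs the vinyl group to the Re face, the mirror image of the Si-face delivery of (−)-MIB, and sets C11 as R under reagent control.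

Step 9
Reactants: 11 hept-1-yne; 12 (S)-epichlorohydrin
Product: 14 (S)-1-chlorodec-4-yn-2-ol, via lithium hept-1-yn-1-ide 13 (not isolated)
Conditions: n-BuLi, THF, −78 °C; BF3·OEt2; 12, −78 °C; aq. NH4Cl
Reagents that add atoms: none
Why: BF3-promoted SN2 opening of the epoxide by the lithium acetylide at the unsubstituted ring carbon; the stereocentre (C14 of the target) and the C–Cl bond are not involved, so the S configuration of 12 is carried over.

Step 10
Reactants: 14 (S)-1-chlorodec-4-yn-2-ol
Product: 15 (S,Z)-1-chlorodec-4-en-2-ol
Conditions: H2 (1 atm), Pd/CaCO3 poisoned with Pb(OAc)2, quinoline, EtOAc, rt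
Reagents that add atoms: none
Why: Semi-hydrogenation on poisoned palladium adds H2 syn and gives the Z alkene; it is done before the vinyl group exists, so no terminal alkene can be over-reduced, and the chloride and hydroxyl are inert.

Step 11
Reactants: 15 (S,Z)-1-chlorodec-4-en-2-ol
Product: 17 (S,Z)-undeca-1,5-dien-3-ol, via (S,Z)-2-(oct-2-en-1-yl)oxirane 16 (not isolated)
Conditions: Me3S+ I− (4 equiv), n-BuLi (3.9 equiv), THF, −10 °C; 15, −10 °C to rt
Reagents that add atoms: trimethylsulfonium iodide, C[S+](C)C.[I-]
Why: The first equivalent of dimethylsulfonium methylide acts as base and closes 15 to epoxide 16 (intramolecular etherification that does not touch the stereocentre). The ylide then opens 16 at the terminal carbon and a further equivalent triggers loss of Me2S from the oxido sulfonium salt, which is the known one-carbon homologation of epoxides to allylic alcohols; C14 keeps its configuration.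

Step 12
Reactants: 10 (R)-1-((1R,2R)-2-((R)-1-hydroxyallyl)cyclopropyl)but-3-en-1-yl pent-4-enoate; 17 (S,Z)-undeca-1,5-dien-3-ol
Product: 19 target, via ring-closed lactone vinyl carbinol 18 (not isolated)
Conditions: RuCl2(H2IMes)(=CH-C6H4-2-OiPr) (second-generation Hoveyda–Grubbs catalyst, 10 mol%), 1,4-benzoquinone (20 mol%), CH2Cl2 (1 mM in 10), 40 °C, argon sparge; then 17 (4 equiv), further catalyst (5 mol%), solvent distilled off to ca. 0.05 M, 40 °C
Reagents that add atoms: none
Why: Both events follow the Chauvin mechanism, [2+2] cycloaddition of a ruthenium alkylidene to an alkene and cycloreversion of the ruthenacyclobutane; the closest known reaction types are ring-closing metathesis of pent-4-enoates of homoallylic alcohols to oct-4-enolides and cross-metathesis of two secondary allylic alcohols. In the dilute first stage the catalyst loads on the unhindered pentenoate or allyl terminus of 10 and is trapped by the other, so the eight-membered ring (O, C1–C7) closes by ring-closing metathesis at C4=C5 with loss of ethene, and a ring of this size can hold only the Z alkene. The C11 vinyl group is branched at its allylic carbon and initiates more slowly, and it has no good ring to close: onto C5 it would place the trans-cyclopropane in a seven-membered ring, and onto C4 it would give a ten-membered ring, which forms more slowly than the eight-membered ring between the two unhindered termini. After excess 17 is added and the solution concentrated, the vinyl carbinols of 18 and 17 exchange their methylene groups for each other, forming C12=C13 with loss of a second ethene. No stereocentre is created; C7, C8, C10, C11 and C14 are spectators, provided ruthenium hydride isomerisation of the allylic alcohols is suppressed, which is the role of 1,4-benzoquinone. The E geometry at C12=C13 follows from the reversibility of cross-metathesis between two allylic carbinols, which settles on the less crowded trans alkene. The excess of the readily made partner 17 favours the cross product over homodimers. The internal Z alkenes C4=C5 and C16=C17 are spared because 1,2-disubstituted alkenes react far more slowly than vinyl groups, helped by the argon sparge that removes ethene and keeps the ring-opening methylidene species scarce.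

## Compound list

1 | (E)-but-2-ene-1,4-diol | OC/C=C/CO | starting material
2 | (E)-4-((tert-butyldiphenylsilyl)oxy)but-2-en-1-ol | CC(C)(C)[Si](c1ccccc1)(c1ccccc1)OC/C=C/CO | intermediate
3 | ((1R,2R)-2-(((tert-butyldiphenylsilyl)oxy)methyl)cyclopropyl)methanol | CC(C)(C)[Si](c1ccccc1)(c1ccccc1)OC[C@@H]1C[C@H]1CO | intermediate
4 | (1R,2R)-2-(((tert-butyldiphenylsilyl)oxy)methyl)cyclopropane-1-carbaldehyde | CC(C)(C)[Si](c1ccccc1)(c1ccccc1)OC[C@@H]1C[C@H]1C=O | intermediate
5 | (R)-1-((1R,2R)-2-(((tert-butyldiphenylsilyl)oxy)methyl)cyclopropyl)but-3-en-1-ol | CC(C)(C)[Si](c1ccccc1)(c1ccccc1)OC[C@@H]1C[C@H]1[C@H](O)CC=C | intermediate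
6 | pent-4-enoic acid | C=CCCC(=O)O | starting material
7 | (R)-1-((1R,2R)-2-(((tert-butyldiphenylsilyl)oxy)methyl)cyclopropyl)but-3-en-1-yl pent-4-enoate | CC(C)(C)[Si](c1ccccc1)(c1ccccc1)OC[C@@H]1C[C@H]1[C@H](OC(=O)CCC=C)CC=C | intermediate
8 | (R)-1-((1R,2R)-2-(hydroxymethyl)cyclopropyl)but-3-en-1-yl pent-4-enoate | OC[C@@H]1C[C@H]1[C@H](OC(=O)CCC=C)CC=C | intermediate
9 | (R)-1-((1R,2R)-2-formylcyclopropyl)but-3-en-1-yl pent-4-enoate | O=C[C@@H]1C[C@H]1[C@H](OC(=O)CCC=C)CC=C | intermediate
10 | (R)-1-((1R,2R)-2-((R)-1-hydroxyallyl)cyclopropyl)but-3-en-1-yl pent-4-enoate (triene ester) | C=C[C@@H](O)[C@@H]1C[C@H]1[C@H](OC(=O)CCC=C)CC=C | intermediate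
11 | hept-1-yne | CCCCCC#C | starting material
12 | (S)-epichlorohydrin | ClC[C@@H]1CO1 | starting material
13 | lithium hept-1-yn-1-ide | [Li]C#CCCCCC | intermediate (not isolated)
14 | (S)-1-chlorodec-4-yn-2-ol | ClC[C@@H](O)CC#CCCCCC | intermediate
15 | (S,Z)-1-chlorodec-4-en-2-ol | ClC[C@@H](O)C/C=C\CCCCC | intermediate
16 | (S,Z)-2-(oct-2-en-1-yl)oxirane | C1[C@@H](O1)C/C=C\CCCCC | intermediate (not isolated)
17 | (S,Z)-undeca-1,5-dien-3-ol | C=C[C@@H](O)C/C=C\CCCCC | intermediate
18 | (R,Z)-8-((1R,2R)-2-((R)-1-hydroxyallyl)cyclopropyl)-3,4,7,8-tetrahydro-2H-oxocin-2-one | C=C[C@@H](O)[C@@H]1C[C@H]1[C@H]1C/C=C\CCC(=O)O1 | intermediate (not isolated)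
19 | (R,Z)-8-((1R,2R)-2-((1R,2E,4S,6Z)-1,4-dihydroxydodeca-2,6-dien-1-yl)cyclopropyl)-3,4,7,8-tetrahydro-2H-oxocin-2-one | CCCCC/C=C\C[C@H](O)/C=C/[C@@H](O)[C@@H]1C[C@H]1[C@H]1C/C=C\CCC(=O)O1 | target

## Step count and risks

Total: 12 steps (8 to the triene ester 10, 3 to the dienol 17, 1 for the union). Longest linear sequence: 9 steps (steps 1–8 and 12).

**Step 12 (key step).** Three processes may go wrong.
- Intermolecular metathesis may outrun the eight-membered ring closure, because the ester prefers the s-trans conformation that holds the two termini apart.
- In the concentrated second stage the strained ring alkene may be re-opened by methylidene or by the excess partner, and long exposure to the catalyst may isomerise the allylic carbinols to ketones.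
- The cross-metathesis may stay statistical.

Fallback (sets out from 7, returns at 18 and so at 19): the two metatheses are separated and the ring is closed where only two alkenes exist. Ring-closing metathesis of silyl ether 7 with the same catalyst at high dilution should give (R,Z)-8-((1R,2R)-2-(((tert-butyldiphenylsilyl)oxy)methyl)cyclopropyl)-3,4,7,8-tetrahydro-2H-oxocin-2-one F1. Desilylation with TBAF and AcOH gives (R,Z)-8-((1R,2R)-2-(hydroxymethyl)cyclopropyl)-3,4,7,8-tetrahydro-2H-oxocin-2-one F2. TEMPO and PhI(OAc)2 give (1R,2R)-2-((2R,4Z)-8-oxo-3,6,7,8-tetrahydro-2H-oxocin-2-yl)cyclopropane-1-carbaldehyde F3. Addition of Zn(CH=CH2)2 with (+)-MIB gives 18, now isolated and purified. Cross-metathesis of 18 with excess 17 at ordinary concentration is then the only event of the last step and gives 19.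

**Step 8.** Poor facial selectivity is the main risk: the uncatalysed addition of the reactive divinylzinc competes with the ligand-accelerated path, and the existing centres may form a mismatched pair with the ligand.

Fallback (sets out from 9, returns at 10): Zn(CH=CH2)2 without ligand adds to 9 to give 10 together with its C11 epimer (R)-1-((1R,2R)-2-((S)-1-hydroxyallyl)cyclopropyl)but-3-en-1-yl pent-4-enoate F4. Sharpless kinetic resolution of the mixture (Ti(OiPr)4, D-(−)-diisopropyl tartrate, t-BuOOH, 4 Å molecular sieves, CH2Cl2, −20 °C) should epoxidise F4 faster, to (R)-1-((1R,2R)-2-((R)-hydroxy((S)-oxiran-2-yl)methyl)cyclopropyl)but-3-en-1-yl pent-4-enoate F5. The slow-reacting 10 is then separated by chromatography. The tartrate is chosen by the rule for 1-alken-3-ols, with the change of substituent priorities at C11 taken into account.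

**Step 11.** The ylide or residual base may remove an allylic C15 hydrogen and open epoxide 16 by elimination instead of attacking its terminal carbon, and conversion may stall at the epoxide because the chlorohydrin consumes ylide.

Fallback (sets out from 15, returns at 17): 15 is closed with K2CO3 in MeOH and the epoxide 16 is isolated. PhSeCH2Li (from (PhSe)2CH2 and n-BuLi, THF, −78 °C) opens it at the terminal carbon to (S,Z)-1-(phenylselanyl)undec-5-en-3-ol F6. Oxidation with H2O2 and pyridine gives (S,Z)-1-(phenylseleninyl)undec-5-en-3-ol F7, not isolated, whose syn-elimination places the new alkene at the chain end and gives 17.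

**Step 10.** Over-reduction to the saturated chain or partial Z-to-E isomerisation on the catalyst would give contaminants of the same polarity that are hard to remove.

Fallback (sets out from 12, returns at 15, replacing steps 9 and 10): carbocupration of acetylene with the cuprate from n-pentyllithium and CuBr·SMe2 (Et2O, −50 to −25 °C) gives lithium di((Z)-hept-1-en-1-yl)cuprate F8, whose Z geometry is fixed by syn addition. F8 opens (S)-epichlorohydrin 12 at the epoxide CH2 and gives 15 directly, so no hydrogenation is needed.

## Further compounds

F1 | step 12 | (R,Z)-8-((1R,2R)-2-(((tert-butyldiphenylsilyl)oxy)methyl)cyclopropyl)-3,4,7,8-tetrahydro-2H-oxocin-2-one | CC(C)(C)[Si](c1ccccc1)(c1ccccc1)OC[C@@H]1C[C@H]1[C@H]1C/C=C\CCC(=O)O1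
F2 | step 12 | (R,Z)-8-((1R,2R)-2-(hydroxymethyl)cyclopropyl)-3,4,7,8-tetrahydro-2H-oxocin-2-one | OC[C@@H]1C[C@H]1[C@H]1C/C=C\CCC(=O)O1
F3 | step 12 | (1R,2R)-2-((2R,4Z)-8-oxo-3,6,7,8-tetrahydro-2H-oxocin-2-yl)cyclopropane-1-carbaldehyde | O=C[C@@H]1C[C@H]1[C@H]1C/C=C\CCC(=O)O1
F4 | step 8 | (R)-1-((1R,2R)-2-((S)-1-hydroxyallyl)cyclopropyl)but-3-en-1-yl pent-4-enoate | C=C[C@H](O)[C@@H]1C[C@H]1[C@H](OC(=O)CCC=C)CC=C
F5 | step 8 | (R)-1-((1R,2R)-2-((R)-hydroxy((S)-oxiran-2-yl)methyl)cyclopropyl)but-3-en-1-yl pent-4-enoate | C1O[C@@H]1[C@H](O)[C@@H]1C[C@H]1[C@H](OC(=O)CCC=C)CC=C
F6 | step 11 | (S,Z)-1-(phenylselanyl)undec-5-en-3-ol | c1ccccc1[Se]CC[C@@H](O)C/C=C\CCCCC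
F7 | step 11 | (S,Z)-1-(phenylseleninyl)undec-5-en-3-ol | O=[Se](c1ccccc1)CC[C@@H](O)C/C=C\CCCCC
F8 | step 10 | lithium di((Z)-hept-1-en-1-yl)cuprate | [Li+].CCCCC/C=C\[Cu-]/C=C\CCCCC
A1 | alternative 1 | (1R,2R)-1,2-bis((S)-2,2-dimethyl-1,3-dioxolan-4-yl)cyclopropane | CC1(C)OC[C@@H](O1)[C@@H]1C[C@H]1[C@H]1COC(C)(C)O1
A2 | alternative 1 | (E)-1,2-bis((S)-2,2-dimethyl-1,3-dioxolan-4-yl)ethene | CC1(C)OC[C@@H](O1)/C=C/[C@H]1COC(C)(C)O1
A3 | alternative 1 | D-mannitol | OC[C@@H](O)[C@@H](O)[C@H](O)[C@H](O)CO
A4 | alternative 2 | C1–C22 skeleton with the (S,S)-1,2-dicyclohexylethanediol boronic ester at C11 and the tert-butyldimethylsilyl ether at C14 | CCCCC/C=C\C[C@H](O[Si](C)(C)C(C)(C)C)/C=C/[C@@H](B1O[C@@H](C2CCCCC2)[C@H](C2CCCCC2)O1)[C@@H]1C[C@H]1[C@H]1C/C=C\CCC(=O)O1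
A5 | alternative 2 | (R,Z)-8-((1R,2R)-2-((4S,5S)-4,5-dicyclohexyl-1,3,2-dioxaborolan-2-yl)cyclopropyl)-3,4,7,8-tetrahydro-2H-oxocin-2-one | B1(O[C@@H](C2CCCCC2)[C@H](C2CCCCC2)O1)[C@@H]1C[C@H]1[C@H]1C/C=C\CCC(=O)O1
A6 | alternative 2 | ((S,1E,5Z)-3-((tert-butyldimethylsilyl)oxy)undeca-1,5-dien-1-yl)magnesium bromide | CCCCC/C=C\C[C@H](O[Si](C)(C)C(C)(C)C)/C=C/[Mg]Br
A7 | alternative 2 | dichloromethyllithium | [Li]C(Cl)Cl
A8 | alternative 3 | tert-butyl (1R,2R)-2-((2R,4Z)-8-oxo-3,6,7,8-tetrahydro-2H-oxocin-2-yl)cyclopropane-1-carboxylate | CC(C)(C)OC(=O)[C@@H]1C[C@H]1[C@H]1C/C=C\CCC(=O)O1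
A9 | alternative 3 | (R,Z)-8-vinyl-3,4,7,8-tetrahydro-2H-oxocin-2-one | C=C[C@H]1C/C=C\CCC(=O)O1
A10 | alternative 3 | tert-butyl diazoacetate | CC(C)(C)OC(=O)C=[N+]=[N-]
A11 | alternative 3 | (1Z,5Z)-cycloocta-1,5-diene | C1/C=C\CC/C=C\C1
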